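**Plan**

- Retrosynthesis: the hydroquinone is unmasked last from its dimethyl ether. Both ketones are traced to carbinols, so the chain is cut at the two C(carbinol)–CH2(allyl) bonds: a prenyl unit and an (E)-arylallyl unit, each added as an α-selective allylbarium reagent to an aldehyde. The arylallyl unit is cut at aryl–CH2 (aryl Grignard plus 2-methyl-2-vinyloxirane).
- The cyclopentane is cut at ring bond C1–C5: aldehyde 14 is the ring-contraction product of the 1,2-dimethylcyclohexene oxide 13 (semipinacol 1,2-shift).
- Enabling feature: ring carbon C1 of the cyclopentane bears a methyl group and an exocyclic carbonyl carbon and sits next to quaternary ring carbon C2. This is the pattern left when a ring CH2 of a cyclohexene oxide migrates onto the methyl-bearing epoxide carbon and the CH–O carbon is pushed out of the ring as CHO.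
- Forward order: six-membered ring from 2-methylcyclohexanone → quaternary C2 by Pd-catalysed decarboxylative allylation → enol triflate, arm shortening, methylation → hydroxyl-directed epoxidation → contraction to the cyclopentane → prenyl side → union with the aryl fragment (made separately) → oxidation → hydroquinone.
- Stereochemistry: C2 comes from the (R)-t-Bu-PHOX ligand. C1 is relayed from C2 by syn (hydroxyl-directed) epoxidation and migration anti to the epoxide oxygen. The E alkene comes from SN2′ opening of the vinyl oxirane and is kept in the barium reagent.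

Key step: step 9

Assumption: the carbinol centres formed in steps 10 and 17 are carried on as epimer mixtures, since both are oxidised to ketones (steps 12 and 18). Compounds 1 and 23 are used as racemates because their stereocentres vanish in the first step in which they react. No step after step 9 can epimerise the two quaternary centres, so the enantiomeric purity set in step 3 is carried through.

**Route**

Step 1
Reactants: 1 2-methylcyclohexanone
Product: 2 trimethyl[(2-methylcyclohex-1-en-1-yl)oxy]silane
Conditions: TMSCl, NaI, Et3N, MeCN, rt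
Reagents that add atoms: chlorotrimethylsilane, C[Si](C)(C)Cl
Why: Thermodynamic silyl enol ether formation: soft enolisation by iodotrimethylsilane formed in situ is reversible, so the tetrasubstituted enol silane should predominate and the minor regioisomer is removed by fractional distillation.

Step 2
Reactants: 2 trimethyl[(2-methylcyclohex-1-en-1-yl)oxy]silane, 3 allyl chloroformate
Product: 5 allyl (2-methylcyclohex-1-en-1-yl) carbonate, via lithium enolate 4 (not isolated)
Conditions: MeLi, THF, 0 °C; then 3, −78 °C → rt
Reagents that add atoms: none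
Why: Si–O cleavage by methyllithium releases the regiodefined lithium enolate without proton transfer, and the hard chloroformate acylates it on oxygen (enolate O-acylation) to give the enol carbonate.

Step 3
Reactants: 5 allyl (2-methylcyclohex-1-en-1-yl) carbonate
Product: 6 (R)-2-allyl-2-methylcyclohexan-1-one
Conditions: Pd2(dba)3 (2.5 mol %), (R)-t-Bu-PHOX (6.25 mol %), THF, 25 °C
Reagents that add atoms: none
Why: Decarboxylative asymmetric Tsuji–Trost allylation: oxidative addition and loss of CO2 give a Pd(allyl) enolate that recombines regiospecifically at the methyl-bearing carbon inside the ligand sphere, and the (R)-ligand, mirror image of the one established to give the (S)-ketone, should set the quaternary centre (future C2) as R.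

Step 4
Reactants: 6 (R)-2-allyl-2-methylcyclohexan-1-one
Product: 8 (R)-6-allyl-6-methylcyclohex-1-en-1-yl trifluoromethanesulfonate, via potassium enolate 7 (not isolated)
Conditions: KHMDS, THF, −78 °C; then PhNTf2, −78 → 0 °C
Reagents that add atoms: N-phenylbis(trifluoromethanesulfonimide), O=S(=O)(N(c1ccccc1)S(=O)(=O)C(F)(F)F)C(F)(F)F
Why: Enol triflate formation: only the ring CH2 beside the carbonyl has α-hydrogens, so enolisation and O-sulfonylation can give one regioisomer only and the quaternary centre is not involved.

Step 5
Reactants: 8 (R)-6-allyl-6-methylcyclohex-1-en-1-yl trifluoromethanesulfonate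
Product: 10 (R)-6-(2-hydroxyethyl)-6-methylcyclohex-1-en-1-yl trifluoromethanesulfonate, via triflate aldehyde 9 (not isolated)
Conditions: O3, CH2Cl2/MeOH, −78 °C (Sudan III end point); Me2S, −78 °C → rt; then NaBH4, 0 °C
Reagents that add atoms: ozone, [O-][O+]=O
Why: Ozonolysis with reductive work-up: electrophilic ozone should cleave the terminal alkene much faster than the electron-poor enol triflate, dimethyl sulfide reduces the peroxidic intermediate to the aldehyde, and borohydride then reduces only that aldehyde, so the arm is shortened without any ketone protection.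

Step 6
Reactants: 10 (R)-6-(2-hydroxyethyl)-6-methylcyclohex-1-en-1-yl trifluoromethanesulfonate
Product: 11 2-[(1R)-1,2-dimethylcyclohex-2-en-1-yl]ethan-1-ol
Conditions: MeB(OH)2, Pd(dppf)Cl2 (5 mol %), K3PO4, dioxane/H2O, 80 °C
Reagents that add atoms: methylboronic acid, CB(O)O
Why: Suzuki–Miyaura methylation of an alkenyl triflate: Pd(0) inserts readily into the C–OTf bond, methyl cannot undergo β-hydride elimination and the free hydroxyl is tolerated, so the trisubstituted ring alkene should form with its position fixed by the triflate.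

Step 7
Reactants: 11 2-[(1R)-1,2-dimethylcyclohex-2-en-1-yl]ethan-1-ol
Product: 12 2-[(1S,2R,6R)-1,2-dimethyl-7-oxabicyclo[4.1.0]heptan-2-yl]ethan-1-ol (epoxide oxygen syn to the hydroxyethyl arm)
Conditions: VO(acac)2 (5 mol %), t-BuOOH (decane), toluene, 0 °C → rt
Reagents that add atoms: tert-butyl hydroperoxide, CC(C)(C)OO
Why: Vanadium-catalysed hydroxyl-directed epoxidation of a bishomoallylic alcohol: the vanadate ester of the arm hydroxyl carries the bound peroxide and, being anchored at C2, can reach only the alkene face on its own side, so the epoxide should form syn to the arm and both epoxide stereocentres are set by C2.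

Step 8
Reactants: 12 2-[(1S,2R,6R)-1,2-dimethyl-7-oxabicyclo[4.1.0]heptan-2-yl]ethan-1-ol
Product: 13 tert-butyl{2-[(1S,2R,6R)-1,2-dimethyl-7-oxabicyclo[4.1.0]heptan-2-yl]ethoxy}dimethylsilane
Conditions: TBSCl, imidazole, DMF, 0 °C → rt
Reagents that add atoms: tert-butyldimethylsilyl chloride, CC(C)(C)[Si](C)(C)Cl
Why: Imidazole-promoted silylation caps the hydroxyl so that it can neither bind the Lewis acid nor capture the tertiary cation in the next step, and the epoxide is inert to these mildly basic conditions.

Step 9
Reactants: 13 tert-butyl{2-[(1S,2R,6R)-1,2-dimethyl-7-oxabicyclo[4.1.0]heptan-2-yl]ethoxy}dimethylsilane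
Product: 14 (1R,2R)-2-[2-(tert-butyldimethylsilyloxy)ethyl]-1,2-dimethylcyclopentane-1-carbaldehyde
Conditions: methylaluminium bis(4-bromo-2,6-di-tert-butylphenoxide) (MABR, 20 mol %, preformed from Me3Al and the phenol), CH2Cl2, −78 → −20 °C
Reagents that add atoms: none
Why: Meinwald (semipinacol) rearrangement: the oxophilic, very bulky aluminium phenoxide binds the epoxide oxygen, the C1–O bond at the methyl-bearing tertiary carbon ionises, and the ring CH2 (C5) shifts from C6 to C1 as C6 collapses to the formyl carbon. The closest known reaction type is the MABR- or BF3-promoted conversion of 1-methylcyclohexene oxides into 1-methylcyclopentanecarbaldehydes. The cyclopentane is closed by a suprafacial 1,2-alkyl shift (ring contraction: the C5–C1 bond forms as the C5–C6 bond breaks), not by an end-to-end cyclisation. The new quaternary stereocentre C1 is controlled by the epoxide configuration, because C5 arrives anti to the departing oxygen (inversion at C1); with the oxygen syn to the C2 arm this places the formyl group cis to the arm and the two methyl groups cis, i.e. (1R,2R). The step needs ring-bond rather than hydride migration, which the bulky aluminium reagent is known to favour, opening at C1 rather than C6, which the tertiary centre secures, and a silent arm oxygen, which the tert-butyldimethylsilyl group secures.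

Step 10
Reactants: 14 (1R,2R)-2-[2-(tert-butyldimethylsilyloxy)ethyl]-1,2-dimethylcyclopentane-1-carbaldehyde, 15 1-chloro-3-methylbut-2-ene (prenyl chloride)
Product: 17 1-[(1R,2R)-2-[2-(tert-butyldimethylsilyloxy)ethyl]-1,2-dimethylcyclopentyl]-4-methylpent-3-en-1-ol (carbinol epimers), via prenylbarium chloride 16 (not isolated)
Conditions: BaI2, lithium biphenylide, THF, rt; 15, −78 °C; then 14, −78 °C; aq NH4Cl
Reagents that add atoms: none
Why: Allylbarium carbonyl addition: prenylbarium made from the chloride and activated barium at −78 °C should attack aldehydes through its unsubstituted α-carbon, and γ-attack is further disfavoured here because it would build a third contiguous quaternary carbon beside the non-enolisable neopentyl aldehyde; the new carbinol centre forms unselectively and is erased in step 12.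

Step 11
Reactants: 17 1-[(1R,2R)-2-[2-(tert-butyldimethylsilyloxy)ethyl]-1,2-dimethylcyclopentyl]-4-methylpent-3-en-1-ol
Product: 18 1-[(1R,2R)-2-(2-hydroxyethyl)-1,2-dimethylcyclopentyl]-4-methylpent-3-en-1-ol (carbinol epimers)
Conditions: HF·pyridine, pyridine/THF, 0 °C → rt
Reagents that add atoms: none
Why: Fluoride cleavage of the primary silyl ether (Si–F bond formation) under pyridine buffer should leave the trisubstituted alkene and the hindered secondary carbinol unchanged, and it is done before any β,γ-unsaturated ketone exists.

Step 12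
Reactants: 18 1-[(1R,2R)-2-(2-hydroxyethyl)-1,2-dimethylcyclopentyl]-4-methylpent-3-en-1-ol
Product: 19 2-[(1R,2R)-1,2-dimethyl-2-(4-methylpent-3-enoyl)cyclopentyl]acetaldehyde
Conditions: Dess–Martin periodinane (3 equiv), NaHCO3, CH2Cl2, 0 °C → rt
Reagents that add atoms: none
Why: Dess–Martin oxidation: with excess reagent both hydroxyls exchange onto iodine(V) before either is oxidised, so the primary carbinol should become the aldehyde and the secondary one the ketone rather than a lactol or lactone, and the neutral medium keeps the β,γ-alkene out of conjugation.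

Step 13
Reactants: 20 4-methoxy-2-methylphenol
Product: 21 2-bromo-4-methoxy-6-methylphenol
Conditions: NBS, i-Pr2NH (10 mol %), CH2Cl2, 0 °C
Reagents that add atoms: N-bromosuccinimide, O=C1CCC(=O)N1Br
Why: Amine-catalysed NBS bromination (electrophilic aromatic substitution): the free hydroxyl is the strongest director and delivers bromine to its only open ortho position, para being occupied by the methoxy group.

Step 14
Reactants: 21 2-bromo-4-methoxy-6-methylphenol
Product: 22 1-bromo-2,5-dimethoxy-3-methylbenzene
Conditions: MeI, K2CO3, acetone, reflux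
Reagents that add atoms: iodomethane, CI
Why: Williamson ether synthesis turns the phenol into the second methyl ether, giving a hydroquinone dimethyl ether that withstands the organometallic steps and can be removed oxidatively at the end.

Step 15
Reactants: 22 1-bromo-2,5-dimethoxy-3-methylbenzene, 23 2-methyl-2-vinyloxirane
Product: 25 (E)-4-(2,5-dimethoxy-3-methylphenyl)-2-methylbut-2-en-1-ol, via aryl Grignard reagent 24 (not isolated)
Conditions: Mg, THF, reflux; then CuI (10 mol %), 23, THF, −30 → 0 °C; aq NH4Cl
Reagents that add atoms: none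
Why: Grignard formation followed by copper-catalysed SN2′ opening of the vinyl oxirane: the arylcopper adds at the vinyl terminus anti to the breaking C–O bond through the s-trans conformer, which should give the (E)-trisubstituted allylic alcohol, any Z isomer being removed by chromatography here.

Step 16
Reactants: 25 (E)-4-(2,5-dimethoxy-3-methylphenyl)-2-methylbut-2-en-1-ol
Product: 26 1-[(E)-4-chloro-3-methylbut-2-en-1-yl]-2,5-dimethoxy-3-methylbenzene
Conditions: PPh3, CCl4, reflux
Reagents that add atoms: tetrachloromethane, ClC(Cl)(Cl)Cl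
Why: Appel chlorination: the primary oxyphosphonium is displaced by chloride at the same carbon (SN2), so the allylic chloride should form without allylic transposition or loss of the E geometry.

Step 17
Reactants: 19 2-[(1R,2R)-1,2-dimethyl-2-(4-methylpent-3-enoyl)cyclopentyl]acetaldehyde, 26 1-[(E)-4-chloro-3-methylbut-2-en-1-yl]-2,5-dimethoxy-3-methylbenzene
Product: 28 1-{(1R,2R)-2-[(E)-6-(2,5-dimethoxy-3-methylphenyl)-2-hydroxy-4-methylhex-4-en-1-yl]-1,2-dimethylcyclopentyl}-4-methylpent-3-en-1-one (carbinol epimers), via allylbarium chloride 27 (not isolated)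
Conditions: BaI2, lithium biphenylide, THF, rt; 26, −78 °C; then 19, −78 °C; aq NH4Cl
Reagents that add atoms: none
Why: Allylbarium carbonyl addition: the allylic barium made at −78 °C should keep its E geometry and attack through its α-CH2, and the aldehyde is far more electrophilic than the ketone shielded by two quaternary carbons, so the linear homoallylic alcohol is expected; the carbinol centre forms unselectively and is erased in step 18.

Step 18
Reactants: 28 1-{(1R,2R)-2-[(E)-6-(2,5-dimethoxy-3-methylphenyl)-2-hydroxy-4-methylhex-4-en-1-yl]-1,2-dimethylcyclopentyl}-4-methylpent-3-en-1-one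
Product: 29 (E)-6-(2,5-dimethoxy-3-methylphenyl)-1-[(1R,2R)-1,2-dimethyl-2-(4-methylpent-3-enoyl)cyclopentyl]-4-methylhex-4-en-2-one
Conditions: Dess–Martin periodinane, NaHCO3, CH2Cl2, 0 °C
Reagents that add atoms: none
Why: Dess–Martin oxidation under bicarbonate buffer converts the homoallylic alcohol into the β,γ-unsaturated ketone under neutral conditions, so neither double bond should move into conjugation and the 1,5-diketone should not undergo aldol closure.

Step 19
Reactants: 29 (E)-6-(2,5-dimethoxy-3-methylphenyl)-1-[(1R,2R)-1,2-dimethyl-2-(4-methylpent-3-enoyl)cyclopentyl]-4-methylhex-4-en-2-one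
Product: 31 (E)-6-(2,5-dihydroxy-3-methylphenyl)-1-[(1R,2R)-1,2-dimethyl-2-(4-methylpent-3-enoyl)cyclopentyl]-4-methylhex-4-en-2-one (CNP0294415.1), via quinone 30 (not isolated)
Conditions: CAN, MeCN/H2O, 0 °C; then Na2S2O4, H2O/EtOAc, rt
Reagents that add atoms: water, O
Why: Cerium(IV) oxidative demethylation of the hydroquinone dimethyl ether (water adds at both ipso carbons and methanol leaves) gives the p-quinone, which dithionite reduces to the hydroquinone in the same work-up; isolated trisubstituted alkenes, ketones and the quaternary stereocentres are inert to both reagents.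

**Compound list**

1 | 2-methylcyclohexanone (racemic) | CC1CCCCC1=O | starting material
2 | trimethyl[(2-methylcyclohex-1-en-1-yl)oxy]silane | CC1=C(O[Si](C)(C)C)CCCC1 | intermediate
3 | allyl chloroformate | C=CCOC(Cl)=O | starting material
4 | lithium 2-methylcyclohex-1-en-1-olate | CC1=C([O-])CCCC1.[Li+] | intermediate
5 | allyl (2-methylcyclohex-1-en-1-yl) carbonate | C=CCOC(=O)OC1=C(C)CCCC1 | intermediate
6 | (R)-2-allyl-2-methylcyclohexan-1-one | O=C1CCCC[C@]1(C)CC=C | intermediate
7 | potassium (R)-6-allyl-6-methylcyclohex-1-en-1-olate | [K+].[O-]C1=CCCC[C@]1(C)CC=C | intermediate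
8 | (R)-6-allyl-6-methylcyclohex-1-en-1-yl trifluoromethanesulfonate | O=S(=O)(OC1=CCCC[C@]1(C)CC=C)C(F)(F)F | intermediate
9 | (R)-6-methyl-6-(2-oxoethyl)cyclohex-1-en-1-yl trifluoromethanesulfonate | O=S(=O)(OC1=CCCC[C@]1(C)CC=O)C(F)(F)F | intermediate
10 | (R)-6-(2-hydroxyethyl)-6-methylcyclohex-1-en-1-yl trifluoromethanesulfonate | O=S(=O)(OC1=CCCC[C@]1(C)CCO)C(F)(F)F | intermediate
11 | 2-[(1R)-1,2-dimethylcyclohex-2-en-1-yl]ethan-1-ol | CC1=CCCC[C@]1(C)CCO | intermediate
12 | 2-[(1S,2R,6R)-1,2-dimethyl-7-oxabicyclo[4.1.0]heptan-2-yl]ethan-1-ol (epoxide syn to the arm) | C[C@@]12O[C@@H]1CCC[C@]2(C)CCO | intermediate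
13 | tert-butyl{2-[(1S,2R,6R)-1,2-dimethyl-7-oxabicyclo[4.1.0]heptan-2-yl]ethoxy}dimethylsilane | C[C@@]12O[C@@H]1CCC[C@]2(C)CCO[Si](C)(C)C(C)(C)C | intermediate
14 | (1R,2R)-2-[2-(tert-butyldimethylsilyloxy)ethyl]-1,2-dimethylcyclopentane-1-carbaldehyde (methyls cis) | O=C[C@]1(C)CCC[C@]1(C)CCO[Si](C)(C)C(C)(C)C | intermediate
15 | 1-chloro-3-methylbut-2-ene (prenyl chloride) | CC(C)=CCCl | starting material
16 | (3-methylbut-2-en-1-yl)barium chloride | CC(C)=CC[Ba]Cl | intermediate
17 | 1-[(1R,2R)-2-[2-(tert-butyldimethylsilyloxy)ethyl]-1,2-dimethylcyclopentyl]-4-methylpent-3-en-1-ol (carbinol epimers) | CC(C)=CCC(O)[C@]1(C)CCC[C@]1(C)CCO[Si](C)(C)C(C)(C)C | intermediate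
18 | 1-[(1R,2R)-2-(2-hydroxyethyl)-1,2-dimethylcyclopentyl]-4-methylpent-3-en-1-ol (carbinol epimers) | CC(C)=CCC(O)[C@]1(C)CCC[C@]1(C)CCO | intermediate
19 | 2-[(1R,2R)-1,2-dimethyl-2-(4-methylpent-3-enoyl)cyclopentyl]acetaldehyde | CC(C)=CCC(=O)[C@]1(C)CCC[C@]1(C)CC=O | intermediate
20 | 4-methoxy-2-methylphenol | COc1ccc(O)c(C)c1 | starting material
21 | 2-bromo-4-methoxy-6-methylphenol | COc1cc(C)c(O)c(Br)c1 | intermediate
22 | 1-bromo-2,5-dimethoxy-3-methylbenzene | COc1cc(C)c(OC)c(Br)c1 | intermediate
23 | 2-methyl-2-vinyloxirane (racemic) | CC1(C=C)CO1 | starting material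
24 | (2,5-dimethoxy-3-methylphenyl)magnesium bromide | COc1cc(C)c(OC)c([Mg]Br)c1 | intermediate
25 | (E)-4-(2,5-dimethoxy-3-methylphenyl)-2-methylbut-2-en-1-ol | COc1cc(C)c(OC)c(C/C=C(\C)CO)c1 | intermediate
26 | 1-[(E)-4-chloro-3-methylbut-2-en-1-yl]-2,5-dimethoxy-3-methylbenzene | COc1cc(C)c(OC)c(C/C=C(\C)CCl)c1 | intermediate
27 | [(E)-4-(2,5-dimethoxy-3-methylphenyl)-2-methylbut-2-en-1-yl]barium chloride | COc1cc(C)c(OC)c(C/C=C(\C)C[Ba]Cl)c1 | intermediate
28 | 1-{(1R,2R)-2-[(E)-6-(2,5-dimethoxy-3-methylphenyl)-2-hydroxy-4-methylhex-4-en-1-yl]-1,2-dimethylcyclopentyl}-4-methylpent-3-en-1-one (carbinol epimers) | CC(C)=CCC(=O)[C@]1(C)CCC[C@]1(C)CC(O)C/C(C)=C/Cc1cc(OC)cc(C)c1OC | intermediate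
29 | (E)-6-(2,5-dimethoxy-3-methylphenyl)-1-[(1R,2R)-1,2-dimethyl-2-(4-methylpent-3-enoyl)cyclopentyl]-4-methylhex-4-en-2-one | CC(C)=CCC(=O)[C@]1(C)CCC[C@]1(C)CC(=O)C/C(C)=C/Cc1cc(OC)cc(C)c1OC | intermediate
30 | 2-{(E)-6-[(1R,2R)-1,2-dimethyl-2-(4-methylpent-3-enoyl)cyclopentyl]-3-methyl-5-oxohex-2-en-1-yl}-6-methyl-1,4-benzoquinone | CC(C)=CCC(=O)[C@]1(C)CCC[C@]1(C)CC(=O)C/C(C)=C/CC1=CC(=O)C=C(C)C1=O | intermediate
31 | (E)-6-(2,5-dihydroxy-3-methylphenyl)-1-[(1R,2R)-1,2-dimethyl-2-(4-methylpent-3-enoyl)cyclopentyl]-4-methylhex-4-en-2-one (CNP0294415.1) | CC(C)=CCC(=O)[C@]1(C)CCC[C@]1(C)CC(=O)C/C(C)=C/Cc1cc(O)cc(C)c1O | target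

**Step count**

Total: 19 steps. Longest linear sequence: 15 steps (steps 1–12 and 17–19, from 2-methylcyclohexanone). The aryl fragment takes 4 steps (13–16) before the union.

**Steps most likely to fail**

(a) Step 9, the ring contraction. Hydride migration from C6 (leading to a cyclohexanone) or capture of the developing cation at C1 by the silyl ether oxygen (five-membered oxonium, then loss of silyl) may outrun the ring-bond shift. The Lewis acid may also be held by the ether oxygen so that turnover stops. The fallback changes the spectator group on the arm and the way back to the route. It sets out from epoxy alcohol 12. Pivaloyl chloride and pyridine should give the epoxy pivalate F1, whose alkyl oxygen is deactivated by the acyl group and whose carbonyl oxygen could reach C1 only through a seven-membered ring. Rearrangement with a full equivalent of the aluminium phenoxide (the ester binds part of it) should give the formyl pivalate F2 by the same anti 1,2-shift. Prenylbarium addition as in step 10 should give the carbinol pivalate F3. Reductive removal of the pivalate with DIBAL-H (CH2Cl2, −78 °C) returns to the route at diol 18.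

(b) Step 17, the fragment union. The arylallyl barium may attack through its γ-carbon, lose its E geometry, couple with unreacted chloride during barium insertion, or isomerise by proton transfer to the benzylic position. As a base it may also enolise the prenyl ketone and trigger aldol closure of the 1,5-keto aldehyde. The fallback replaces the barium reagent by a sulfone-stabilised carbanion. It sets out from chloride 26 and keto aldehyde 19. Sodium benzenesulfinate (DMF, rt) should convert 26 into the allyl sulfone F4. Deprotonation (n-BuLi, THF, −78 °C) and addition to 19 at the sulfonyl-bearing carbon should give the β-hydroxy sulfone F5. Dess–Martin oxidation should give the β-keto sulfone F6. Reductive desulfonylation with SmI2 (THF/MeOH, −78 °C), with α-protonation of the resulting dienolate, returns to the route at diketone 29, so step 18 is not needed.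

(c) Step 7, the directed epoxidation. The remote hydroxyl may bind vanadium too weakly for useful turnover, or the Lewis-acidic metal may let the arm hydroxyl open the new epoxide at C1 in an SN1 sense to a cis-fused tetrahydrofuran. The fallback delivers the oxygen through an iodolactone instead. It sets out from alkene alcohol 11. Oxidation with TEMPO/PhI(OAc)2 in MeCN/H2O should give the carboxylic acid F7. Iodolactonisation (I2, NaHCO3, MeCN/H2O) should give the cis-fused iodolactone F8, because the tethered carboxylate can add to C1 only on the arm face and iodine ends up anti on C6. Methanolysis (K2CO3, MeOH) frees the C1 alkoxide, which displaces the anti iodide to give the syn epoxy ester F9. Reduction of the ester with LiBH4 (THF, 0 °C) returns to the route at epoxy alcohol 12.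

**Further compounds**

F1 | step 9 | 2-[(1S,2R,6R)-1,2-dimethyl-7-oxabicyclo[4.1.0]heptan-2-yl]ethyl pivalate | C[C@@]12O[C@@H]1CCC[C@]2(C)CCOC(=O)C(C)(C)C
F2 | step 9 | 2-[(1R,2R)-2-formyl-1,2-dimethylcyclopentyl]ethyl pivalate | O=C[C@]1(C)CCC[C@]1(C)CCOC(=O)C(C)(C)C
F3 | step 9 | 2-[(1R,2R)-2-(1-hydroxy-4-methylpent-3-en-1-yl)-1,2-dimethylcyclopentyl]ethyl pivalate (carbinol epimers) | CC(C)=CCC(O)[C@]1(C)CCC[C@]1(C)CCOC(=O)C(C)(C)C
F4 | step 17 | {[(E)-4-(2,5-dimethoxy-3-methylphenyl)-2-methylbut-2-en-1-yl]sulfonyl}benzene | COc1cc(C)c(OC)c(C/C=C(\C)CS(=O)(=O)c2ccccc2)c1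
F5 | step 17 | 1-{(1R,2R)-2-[(E)-6-(2,5-dimethoxy-3-methylphenyl)-2-hydroxy-4-methyl-3-(phenylsulfonyl)hex-4-en-1-yl]-1,2-dimethylcyclopentyl}-4-methylpent-3-en-1-one (diastereomer mixture) | CC(C)=CCC(=O)[C@]1(C)CCC[C@]1(C)CC(O)C(/C(C)=C/Cc1cc(OC)cc(C)c1OC)S(=O)(=O)c1ccccc1
F6 | step 17 | (E)-6-(2,5-dimethoxy-3-methylphenyl)-1-[(1R,2R)-1,2-dimethyl-2-(4-methylpent-3-enoyl)cyclopentyl]-4-methyl-3-(phenylsulfonyl)hex-4-en-2-one | CC(C)=CCC(=O)[C@]1(C)CCC[C@]1(C)CC(=O)C(/C(C)=C/Cc1cc(OC)cc(C)c1OC)S(=O)(=O)c1ccccc1
F7 | step 7 | 2-[(1R)-1,2-dimethylcyclohex-2-en-1-yl]acetic acid | CC1=CCCC[C@]1(C)CC(=O)O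
F8 | step 7 | (3aR,7S,7aS)-7-iodo-3a,7a-dimethylhexahydro-1-benzofuran-2(3H)-one | C[C@]12CCC[C@H](I)[C@@]1(C)OC(=O)C2
F9 | step 7 | methyl 2-[(1S,2R,6R)-1,2-dimethyl-7-oxabicyclo[4.1.0]heptan-2-yl]acetate | C[C@@]12O[C@@H]1CCC[C@]2(C)CC(=O)OC
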